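**Retrosynthetic overview**

1. The target is a 7-methoxycoumarin (ring A benzene, ring B pyranone) with a side chain on C6 of ring A: C1(OH)–C2(O-acyl)–C3(CH3)2OH, C1/C2 syn. The tertiary carbinol C3 is first traced back to an isopropenyl group (Markovnikov hydration).
2. Key disconnection, C1–C2: 7-methoxycoumarin-6-carbaldehyde plus a γ-acyloxy-β-methylallyl chromium reagent made catalytically from allylic chloride 9. This one operation sets both new stereocentres, places the (R)-2-methylbutanoate on the C2 oxygen and leaves the C1 hydroxyl free.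
3. Enabling feature: the acylated oxygen sits on C2, between the benzylic carbinol carbon C1 (on C6 of ring A) and C3, whose gem-dimethyl carbinol is a hydrated C(CH3)=CH2 group. C2–C3 is therefore a latent 2-methylallyl unit that carries the ester oxygen on its γ-carbon.
4. Chloride 9 comes from methacrolein and (R)-2-methylbutanoyl chloride; the aldehyde comes from 2-hydroxy-4-methoxybenzaldehyde by bromination, Wittig/lactonisation and Pd-catalysed formylation.
5. Ring order: ring A is bought, ring B is closed in step 2, no further ring is formed.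

Key step: step 6

Assumption (chemistry): the salen ligand enantiomer is taken to be the one that delivers the (1R,2R) adduct in step 6; both antipodes are equally available.

**Route**

Step 1
Reactants: 1 2-hydroxy-4-methoxybenzaldehyde
Product: 2 5-bromo-2-hydroxy-4-methoxybenzaldehyde
Conditions: Br2, AcOH, rt
Reagents that add atoms: bromine, BrBr
Why: Electrophilic aromatic bromination, in which the hydroxyl (para) and the methoxy group (ortho) both direct to C5 while C3 between the two oxygens is hindered.

Step 2
Reactants: 2 5-bromo-2-hydroxy-4-methoxybenzaldehyde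
Product: 4 6-bromo-7-methoxy-2H-chromen-2-one, via hydroxycinnamate ester 3 (not isolated)
Conditions: Ph3P=CHCO2Et, PhNEt2, reflux
Reagents that add atoms: ethyl (triphenylphosphoranylidene)acetate, CCOC(=O)C=P(c1ccccc1)(c1ccccc1)c1ccccc1
Why: Wittig olefination with a stabilised ylide followed by thermal E/Z equilibration and lactonisation of the Z ester by the ortho phenol (6-exo-trig acyl substitution) is the standard salicylaldehyde-to-coumarin annulation and closes ring B.

Step 3
Reactants: 4 6-bromo-7-methoxy-2H-chromen-2-one
Product: 5 7-methoxy-2-oxo-2H-chromene-6-carbaldehyde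
Conditions: Pd(PPh3)2Cl2 (3 mol %), CO (1 atm), HCO2Na, DMF, 100 °C
Reagents that add atoms: carbon monoxide, [C-]#[O+]
Why: Palladium-catalysed reductive carbonylation of an aryl bromide (oxidative addition to zerovalent palladium, CO insertion, formate-derived hydride transfer with loss of CO2, reductive elimination), which tolerates the lactone and the aryl ether.

Step 4
Reactants: 6 (R)-2-methylbutanoic acid
Product: 7 (R)-2-methylbutanoyl chloride
Conditions: (COCl)2, DMF (cat.), CH2Cl2, 0 °C to rt
Reagents that add atoms: oxalyl chloride, ClC(=O)C(=O)Cl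
Why: Acid chloride formation through the Vilsmeier-type chloroiminium activator runs without base, so no ketene forms and the α-stereocentre should be retained.

Step 5
Reactants: 7 (R)-2-methylbutanoyl chloride; 8 methacrolein (2-methylprop-2-enal)
Product: 9 3-chloro-2-methylprop-1-en-1-yl (2R)-2-methylbutanoate (E/Z mixture)
Conditions: ZnCl2 (2 mol %), CH2Cl2, −20 °C to rt
Reagents that add atoms: none
Why: Lewis acid-catalysed 1,4-addition of an acyl chloride to an enal (O-acylation of the carbonyl, conjugate delivery of chloride) gives the γ-acyloxyallyl chloride; both alkene isomers and any allylic 1,2-adduct should converge on the same allyl chromium species in step 6, so the mixture is used as such.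

Step 6
Reactants: 5 7-methoxy-2-oxo-2H-chromene-6-carbaldehyde; 9 3-chloro-2-methylprop-1-en-1-yl (2R)-2-methylbutanoate
Product: 11 (1R,2R)-1-hydroxy-1-(7-methoxy-2-oxo-2H-chromen-6-yl)-3-methylbut-3-en-2-yl (2R)-2-methylbutanoate, via trimethylsilyl ether 10 (not isolated)
Conditions: CrCl3 (10 mol %), Mn powder, the appropriate enantiomer of trans-N,N'-bis(3,5-di-tert-butylsalicylidene)-1,2-cyclohexanediamine (12 mol %), Et3N (25 mol %), TMSCl, MeCN, rt; then 1 M HCl, THF, 0 °C
Reagents that add atoms: chlorotrimethylsilane, C[Si](C)(C)Cl (its Me3Si group is carried by intermediate 10 only; none of it remains in 11)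
Why: Mn reduces CrCl3 to the divalent state, the salen-bound divalent chromium converts the allylic C–Cl bond of 9 in two one-electron steps into a γ-acyloxy-β-methylallyl chromium species in the trivalent state, this adds through its oxygen-bearing γ-carbon to the formyl carbon of 5, and TMSCl silylates the chromium alkoxide to 10, which frees the catalyst and keeps the ester on the C2 oxygen until mild acid releases 11. The closest known reaction type is the salen–chromium-catalysed asymmetric Nozaki–Hiyama–Kishi addition of 3-halopropenyl esters to aromatic aldehydes under Mn/TMSCl turnover, which gives syn-1,2-diol monoesters. No ring is closed. The syn relationship of the C1 hydroxyl and the C2 acyloxy group should come from the transition state, in which the allyl unit reacts with its acyloxy group cis to the chromium-bearing CH2 (held by an ester O→Cr contact), and the absolute configuration at both carbons (Si-face attack on the aldehyde, 1R,2R) should come from the twofold-symmetric salen ligand, the (2R) acyl centre being a spectator. The step needs γ- over α-regioselectivity, which the allylic transposition inherent in carbonyl allylation secures, aldehyde over lactone and ester chemoselectivity, which the mild organochromium nucleophile secures, and syn and facial selectivity from the catalyst; any minor stereoisomer is a diastereomer of 11 because of the enantiopure acyl group and should be removable by chromatography.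

Step 7
Reactants: 11 (1R,2R)-1-hydroxy-1-(7-methoxy-2-oxo-2H-chromen-6-yl)-3-methylbut-3-en-2-yl (2R)-2-methylbutanoate
Product: 12 (1R,2S)-1,3-dihydroxy-1-(7-methoxy-2-oxo-2H-chromen-6-yl)-3-methylbutan-2-yl (2R)-2-methylbutanoate
Conditions: Co(acac)2 (20 mol %), PhSiH3, O2 (1 atm), THF, rt
Reagents that add atoms: dioxygen, O=O
Why: Mukaiyama hydration, in which hydrogen-atom transfer from a cobalt hydride to the electron-rich 1,1-disubstituted alkene gives the tertiary radical, O2 traps it and the silane reduces the peroxide to the Markovnikov alcohol; the conditions are neutral (no acyl migration), no stereocentre is formed or touched (the C2 descriptor changes from R to S only through the priority change at C3), and the conjugated, electron-poor C3=C4 bond of ring B is expected to react more slowly.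

**Compound list**

1 | 2-hydroxy-4-methoxybenzaldehyde | COc1ccc(C=O)c(O)c1 | starting material
2 | 5-bromo-2-hydroxy-4-methoxybenzaldehyde | COc1cc(O)c(C=O)cc1Br | intermediate
3 | ethyl 3-(5-bromo-2-hydroxy-4-methoxyphenyl)prop-2-enoate (E/Z mixture formed in the flask; the Z isomer lactonises) | CCOC(=O)C=Cc1cc(Br)c(OC)cc1O | intermediate
4 | 6-bromo-7-methoxy-2H-chromen-2-one | COc1cc2oc(=O)ccc2cc1Br | intermediate
5 | 7-methoxy-2-oxo-2H-chromene-6-carbaldehyde | COc1cc2oc(=O)ccc2cc1C=O | intermediate
6 | (R)-2-methylbutanoic acid | CC[C@@H](C)C(=O)O | starting material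
7 | (R)-2-methylbutanoyl chloride | CC[C@@H](C)C(=O)Cl | intermediate
8 | methacrolein (2-methylprop-2-enal) | CC(=C)C=O | starting material
9 | 3-chloro-2-methylprop-1-en-1-yl (2R)-2-methylbutanoate (E/Z mixture) | CC[C@@H](C)C(=O)OC=C(C)CCl | intermediate
10 | (1R,2R)-1-(7-methoxy-2-oxo-2H-chromen-6-yl)-3-methyl-1-[(trimethylsilyl)oxy]but-3-en-2-yl (2R)-2-methylbutanoate (formed in the flask) | CC[C@@H](C)C(=O)O[C@@H]([C@H](O[Si](C)(C)C)c1cc2ccc(=O)oc2cc1OC)C(C)=C | intermediate
11 | (1R,2R)-1-hydroxy-1-(7-methoxy-2-oxo-2H-chromen-6-yl)-3-methylbut-3-en-2-yl (2R)-2-methylbutanoate | CC[C@@H](C)C(=O)O[C@@H]([C@H](O)c1cc2ccc(=O)oc2cc1OC)C(C)=C | intermediate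
12 | (1R,2S)-1,3-dihydroxy-1-(7-methoxy-2-oxo-2H-chromen-6-yl)-3-methylbutan-2-yl (2R)-2-methylbutanoate | CC[C@@H](C)C(=O)O[C@@H]([C@H](O)c1cc2ccc(=O)oc2cc1OC)C(C)(C)O | target

**Step count and risks**

Total step count: 7. Longest linear sequence: 5 steps (steps 1, 2, 3, 6, 7); the reagent branch (steps 4, 5) joins at step 6.

Steps most likely to fail:

1. Step 6. The allyl transfer may show insufficient syn/anti or facial control (the β-methyl group and the ortho-methoxy group are not present in the parent cases). Pinacol coupling of 5 may compete, and the acyl group may migrate before the alkoxide is silylated. Fallback, setting out from 5 and returning at 11: the same bond is made by a chiral phosphoric acid-catalysed syn-alkoxyallylboration and the ester is introduced afterwards.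
   - 4-Methoxyphenol is alkylated with 3-chloro-2-methylpropene (K2CO3, acetone, reflux) to methallyl 4-methoxyphenyl ether F1.
   - Deprotonation (s-BuLi, THF, −78 °C) and trapping of the cis-chelated allyllithium with 2-isopropoxy-4,4,5,5-tetramethyl-1,3,2-dioxaborolane should give the (Z)-γ-aryloxy-β-methylallyl pinacol boronate F2.
   - F2 should add to 5 under catalysis by 3,3'-bis(2,4,6-triisopropylphenyl)-1,1'-binaphthyl-2,2'-diyl hydrogen phosphate (antipode chosen for the 1R,2R series; toluene, −40 °C) through a chair transition state to the syn ether alcohol F3.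
   - TBSOTf and 2,6-lutidine (CH2Cl2, 0 °C) protect the C1 hydroxyl as silyl ether F4.
   - (NH4)2Ce(NO3)6 in MeCN/H2O at 0 °C removes the 4-methoxyphenyl group to give alcohol F5.
   - Acylation with 7 (pyridine, DMAP cat., CH2Cl2, 0 °C) gives ester F6.
   - HF·pyridine in THF removes the silyl group to give 11.

2. Step 7. Hydrogen-atom transfer to the conjugated C3=C4 bond of ring B may compete with hydration of the isopropenyl group, or the peroxide stage may be reduced incompletely. Fallback, setting out from 11 and returning at 12: a polar sequence that only addresses the electron-rich alkene.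
   - mCPBA with NaHCO3 (CH2Cl2, 0 °C) should give epoxide F7; its two epimers at the oxirane carbon are of no consequence.
   - LiI and AcOH in THF should open the oxirane at the CH2 terminus to iodohydrin F8.
   - Bu3SnH with AIBN (toluene, 80 °C) removes the iodine by a radical chain to give 12.

3. Step 3. Hydrodebromination of the aryl–palladium intermediate by formate may outrun CO insertion, or oxidative addition at the electron-rich, ortho-alkoxy C–Br bond may be slow. Fallback, setting out from 4 and returning at 5: the formyl carbon is brought in as a vinyl group.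
   - Stille coupling of 4 with Bu3SnCH=CH2 (Pd(PPh3)4, toluene, 100 °C) should give 6-vinyl-7-methoxycoumarin F9.
   - Lemieux–Johnson cleavage (OsO4 cat., NaIO4, 2,6-lutidine, dioxane/H2O, rt) of the electron-rich vinyl group, in preference to the lactone double bond, should give 5.

**Further compounds**

F1 | step 6 | 1-methoxy-4-[(2-methylprop-2-en-1-yl)oxy]benzene | COc1ccc(OCC(C)=C)cc1
F2 | step 6 | 2-[(2Z)-3-(4-methoxyphenoxy)-2-methylprop-2-en-1-yl]-4,4,5,5-tetramethyl-1,3,2-dioxaborolane | COc1ccc(O/C=C(/C)CB2OC(C)(C)C(C)(C)O2)cc1
F3 | step 6 | 6-[(1R,2R)-1-hydroxy-2-(4-methoxyphenoxy)-3-methylbut-3-en-1-yl]-7-methoxy-2H-chromen-2-one | COc1ccc(O[C@@H]([C@H](O)c2cc3ccc(=O)oc3cc2OC)C(C)=C)cc1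
F4 | step 6 | 6-[(1R,2R)-1-[(tert-butyldimethylsilyl)oxy]-2-(4-methoxyphenoxy)-3-methylbut-3-en-1-yl]-7-methoxy-2H-chromen-2-one | COc1ccc(O[C@@H]([C@H](O[Si](C)(C)C(C)(C)C)c2cc3ccc(=O)oc3cc2OC)C(C)=C)cc1
F5 | step 6 | 6-[(1R,2R)-1-[(tert-butyldimethylsilyl)oxy]-2-hydroxy-3-methylbut-3-en-1-yl]-7-methoxy-2H-chromen-2-one | O[C@@H]([C@H](O[Si](C)(C)C(C)(C)C)c1cc2ccc(=O)oc2cc1OC)C(C)=C
F6 | step 6 | (1R,2R)-1-[(tert-butyldimethylsilyl)oxy]-1-(7-methoxy-2-oxo-2H-chromen-6-yl)-3-methylbut-3-en-2-yl (2R)-2-methylbutanoate | CC[C@@H](C)C(=O)O[C@@H]([C@H](O[Si](C)(C)C(C)(C)C)c1cc2ccc(=O)oc2cc1OC)C(C)=C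
F7 | step 7 | (1S,2R)-2-hydroxy-2-(7-methoxy-2-oxo-2H-chromen-6-yl)-1-(2-methyloxiran-2-yl)ethyl (2R)-2-methylbutanoate (both configurations at the oxirane carbon) | CC[C@@H](C)C(=O)O[C@@H]([C@H](O)c1cc2ccc(=O)oc2cc1OC)C1(C)CO1
F8 | step 7 | (1R,2S)-1,3-dihydroxy-4-iodo-1-(7-methoxy-2-oxo-2H-chromen-6-yl)-3-methylbutan-2-yl (2R)-2-methylbutanoate (both configurations at C3) | CC[C@@H](C)C(=O)O[C@@H]([C@H](O)c1cc2ccc(=O)oc2cc1OC)C(C)(O)CI
F9 | step 3 | 6-ethenyl-7-methoxy-2H-chromen-2-one | COc1cc2oc(=O)ccc2cc1C=C
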